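The depside is cut at its aryl ester into a ring A acid and a ring B phenol, and everything rests on building ring B from open-chain pieces. Ring B carries the ester-forming oxygen at C4', para to the C1' carboxyl, a methyl ether at C2' and the side chain at C6'; a ketene carbonyl (C4') and the oxygen of methoxyacetylene (C2') map onto exactly this pair. In one operation, photolysis of an acyclic benzyl 2-diazo-3-oxopent-4-enoate that bears the ketal-masked 2-oxoheptyl chain on C4, in the presence of methoxyacetylene, should form four C–C bonds and the benzene ring, delivering the C4' phenol free and the C2' oxygen already methylated.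

Key step: step 8

Remark: the target is achiral (no stereocenter, no stereogenic double bond); unprimed locants refer to ring A (the acyl ring) and primed locants to ring B (the ring with the free carboxyl).

Step 1
Reactants: 1 hexanal; 2 ethyl 2-(bromomethyl)acrylate
Product: 4 ethyl 4-hydroxy-2-methylidenenonanoate (racemic), via allylindium dibromide 3 (not isolated)
Conditions: indium powder (1.2 equiv), THF/H2O (1:1), rt
Reagents that add atoms: none
Why: Barbier-type allylation in aqueous medium, in which the allylindium species formed from 2 adds to the aldehyde carbonyl; the carbinol stereocenter forms as a racemate and is erased by the oxidation in step 2.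

Step 2
Reactants: 4 ethyl 4-hydroxy-2-methylidenenonanoate
Product: 5 ethyl 2-methylidene-4-oxononanoate
Conditions: Dess–Martin periodinane (1.2 equiv), CH2Cl2, 0 °C to rt
Reagents that add atoms: none
Why: Dess–Martin oxidation of a secondary alcohol under non-basic conditions, which should leave the 1,1-disubstituted double bond out of conjugation with the new ketone.

Step 3
Reactants: 5 ethyl 2-methylidene-4-oxononanoate
Product: 6 ethyl 2-[(2-pentyl-1,3-dioxolan-2-yl)methyl]prop-2-enoate
Conditions: (TMSOCH2)2 (2 equiv), TMSOTf (5 mol %), CH2Cl2, −78 to −20 °C; pyridine quench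
Reagents that add atoms: 1,2-bis(trimethylsilyloxy)ethane, C[Si](C)(C)OCCO[Si](C)(C)C
Why: Noyori ketalization of an unhindered dialkyl ketone at low temperature, chosen because it protects enolizable unsaturated ketones without double-bond migration and does not touch the acrylate.

Step 4
Reactants: 6 ethyl 2-[(2-pentyl-1,3-dioxolan-2-yl)methyl]prop-2-enoate
Product: 7 2-[(2-pentyl-1,3-dioxolan-2-yl)methyl]prop-2-enoic acid
Conditions: LiOH·H2O (2 equiv), THF/H2O (3:1), rt; then cold 0.5 M HCl to pH 4
Reagents that add atoms: lithium hydroxide, [Li+].[OH-]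
Why: Saponification of an unhindered ethyl ester; the dioxolane is inert to base and should survive brief contact with weak acid at 0 °C, and the α-substituent slows conjugate addition of hydroxide.

Step 5
Reactants: 7 2-[(2-pentyl-1,3-dioxolan-2-yl)methyl]prop-2-enoic acid; 8 mono-benzyl malonate
Product: 11 benzyl 3-oxo-4-[(2-pentyl-1,3-dioxolan-2-yl)methyl]pent-4-enoate, via acyl imidazolide 9 (not isolated), via acylmalonic half-ester 10 (not isolated)
Conditions: CDI (1.1 equiv), THF, rt; then 8 (1.5 equiv), MgCl2 (1.5 equiv), Et3N (3 equiv), MeCN, rt to 40 °C; pH 4 citrate work-up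
Reagents that add atoms: none
Why: Masamune–Brooks homologation, in which the acyl imidazolide C-acylates the magnesium enolate of the malonate half-ester and the racemic adduct 10 loses CO2 under near-neutral conditions that spare the dioxolane.

Step 6
Reactants: 11 benzyl 3-oxo-4-[(2-pentyl-1,3-dioxolan-2-yl)methyl]pent-4-enoate
Product: 12 benzyl 2-diazo-3-oxo-4-[(2-pentyl-1,3-dioxolan-2-yl)methyl]pent-4-enoate
Conditions: p-ABSA (1.2 equiv), Et3N (1.5 equiv), MeCN, 0 °C to rt
Reagents that add atoms: 4-acetamidobenzenesulfonyl azide (p-ABSA), CC(=O)Nc1ccc(cc1)S(=O)(=O)N=[N+]=[N-]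
Why: Regitz diazo transfer to the doubly activated methylene of a β-keto ester, which should be fast enough at 0 °C to outrun Michael self-condensation of the α-substituted enone.

Step 7
Reactants: 13 chloroacetaldehyde dimethyl acetal
Product: 16 methoxyacetylene, via 1-chloro-2-methoxyethene 14 (not isolated), via sodium methoxyacetylide 15 (not isolated)
Conditions: NaNH2 (3 equiv), liq. NH3, −33 °C; then cold sat. aq NaCl, −70 °C to rt; distilled into a −78 °C trap (bp about 23 °C), kept as a cold solution in ClCH2CH2Cl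
Reagents that add atoms: none
Why: Twofold base-induced β-elimination (loss of methanol, then of HCl) with NaNH2 in liquid ammonia, the established preparation of 1-alkoxyalkynes, followed by protonation of the acetylide.

Step 8
Reactants: 12 benzyl 2-diazo-3-oxo-4-[(2-pentyl-1,3-dioxolan-2-yl)methyl]pent-4-enoate; 16 methoxyacetylene
Product: 21 benzyl 4-hydroxy-2-methoxy-6-[(2-pentyl-1,3-dioxolan-2-yl)methyl]benzoate, via vinylketene 17 (not isolated), via cyclobutenone 18 (not isolated), via dienylketene 19 (not isolated), via cyclohexadienone 20 (not isolated)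
Conditions: hν (300 nm, Pyrex), 16 (5 equiv), ClCH2CH2Cl (0.02 M), 0–5 °C; then sealed vessel, 80 °C
Reagents that add atoms: none
Why: Proposed new method: Light expels N2 from 12 and the alkenyl group shifts to the carbene carbon (Wolff rearrangement, C1'–C6'), giving the benzyloxycarbonyl vinylketene 17, whose electrophilic ketene carbon is attacked by the nucleophilic CH terminus of 16 so that the [2+2] adduct 18 has OMe next to the ester-bearing carbon (C1'–C2' and C3'–C4'). Heating then opens 18 in a reversible four-electron conrotatory process to dienylketene 19, and ring B closes by a thermal disrotatory six-electron electrocyclization between the ketene carbon and the terminal CH2 (C4'–C5'), after which dienone 20 tautomerizes to the phenol. The closest known reaction type is the Danheiser benzannulation, in which vinylketenes from photochemical Wolff rearrangement of unsaturated α-diazo ketones combine with alkoxy- or siloxyacetylenes; a vinylketene with an ester on the ketene carbon has not been shown in it. No stereocenter results, because the quaternary carbon of racemic 18 becomes planar on ring opening. The step needs [2+2] addition at the ketene C=C to win over hetero-[4+2] addition across the ester carbonyl and over acylation of the product phenol, which the weak heterodiene character of an ester C=O, the excess of the strongly nucleophilic ynol ether and dilution should secure, while the polarity match fixes the regiochemistry. Any dienylketene isomer with the ester turned inward can revert through 18, so aromatization is the only irreversible exit.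

Step 9
Reactants: 22 methyl orsellinate (methyl 2,4-dihydroxy-6-methylbenzoate)
Product: 23 methyl 2-hydroxy-4-methoxy-6-methylbenzoate
Conditions: MeI (1.1 equiv), K2CO3 (1.1 equiv), acetone, rt
Reagents that add atoms: iodomethane, CI
Why: Williamson etherification that is selective for the 4-hydroxyl because the 2-hydroxyl is tied up in a hydrogen bond to the ester carbonyl and is far less nucleophilic.

Step 10
Reactants: 23 methyl 2-hydroxy-4-methoxy-6-methylbenzoate
Product: 24 methyl 2-(benzyloxy)-4-methoxy-6-methylbenzoate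
Conditions: BnBr (1.3 equiv), K2CO3 (2 equiv), DMF, 60 °C
Reagents that add atoms: benzyl bromide, BrCc1ccccc1
Why: Williamson etherification of the remaining, hydrogen-bonded 2-hydroxyl under more forcing conditions.

Step 11
Reactants: 24 methyl 2-(benzyloxy)-4-methoxy-6-methylbenzoate; 25 N-methoxy-N-methylhexanamide
Product: 28 methyl 2-(benzyloxy)-4-methoxy-6-(2-oxoheptyl)benzoate, via benzylic lithium species 26 (not isolated), via tetrahedral adduct 27 (not isolated)
Conditions: LiN(i-Pr)2 (1.1 equiv), THF, −78 °C; then 25 (1.2 equiv), −78 °C; AcOH quench at −78 °C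
Reagents that add atoms: none
Why: Lateral (benzylic) lithiation of an ortho-toluate followed by acylation with a Weinreb amide, whose chelated tetrahedral adduct 27 persists until the cold acidic quench and so prevents over-addition and base-induced enol-lactonization.

Step 12
Reactants: 28 methyl 2-(benzyloxy)-4-methoxy-6-(2-oxoheptyl)benzoate
Product: 29 methyl 2-(benzyloxy)-4-methoxy-6-[(2-pentyl-1,3-dioxolan-2-yl)methyl]benzoate
Conditions: (TMSOCH2)2 (2 equiv), TMSOTf (5 mol %), CH2Cl2, −78 to −20 °C; pyridine quench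
Reagents that add atoms: 1,2-bis(trimethylsilyloxy)ethane, C[Si](C)(C)OCCO[Si](C)(C)C
Why: Noyori ketalization at low temperature, which should protect the benzylic ketone without the heating in protic acid that would close it onto the ester as an isocoumarin.

Step 13
Reactants: 29 methyl 2-(benzyloxy)-4-methoxy-6-[(2-pentyl-1,3-dioxolan-2-yl)methyl]benzoate
Product: 30 2-(benzyloxy)-4-methoxy-6-[(2-pentyl-1,3-dioxolan-2-yl)methyl]benzoic acid
Conditions: KOH (10 equiv), DMSO/H2O (4:1), 90 °C; then cold 0.5 M HCl to pH 4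
Reagents that add atoms: potassium hydroxide, [K+].[OH-]
Why: Saponification of a di-ortho-substituted methyl benzoate needs hot KOH in aqueous DMSO, conditions to which the dioxolane and both aryl ethers are inert.

Step 14
Reactants: 30 2-(benzyloxy)-4-methoxy-6-[(2-pentyl-1,3-dioxolan-2-yl)methyl]benzoic acid; 21 benzyl 4-hydroxy-2-methoxy-6-[(2-pentyl-1,3-dioxolan-2-yl)methyl]benzoate
Product: 32 benzyl 4-({2-(benzyloxy)-4-methoxy-6-[(2-pentyl-1,3-dioxolan-2-yl)methyl]benzoyl}oxy)-2-methoxy-6-[(2-pentyl-1,3-dioxolan-2-yl)methyl]benzoate, via O-acylisourea 31 (not isolated)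
Conditions: DCC (1.3 equiv), DMAP (0.3 equiv), CH2Cl2, 0 °C to rt
Reagents that add atoms: none
Why: Steglich esterification, in which DMAP relays the acyl group of the O-acylisourea to the unhindered and fairly acidic 4'-phenol, the only free hydroxyl in either partner, under neutral conditions that keep both dioxolanes.

Step 15
Reactants: 32 the bis-dioxolane depside from step 14
Product: 33 benzyl 4-{[2-(benzyloxy)-4-methoxy-6-(2-oxoheptyl)benzoyl]oxy}-2-methoxy-6-(2-oxoheptyl)benzoate
Conditions: 1 M aq HCl/THF (1:4), rt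
Reagents that add atoms: water, O
Why: Acid-catalysed hydrolysis of both dioxolanes, during which the hindered aryl benzoate, the benzyl ester and the benzyl ether should persist as long as the mixture is not heated, since heat would favour enol-lactonization to an isocoumarin.

Step 16
Reactants: 33 benzyl 4-{[2-(benzyloxy)-4-methoxy-6-(2-oxoheptyl)benzoyl]oxy}-2-methoxy-6-(2-oxoheptyl)benzoate
Product: 34 4-{[2-hydroxy-4-methoxy-6-(2-oxoheptyl)benzoyl]oxy}-2-methoxy-6-(2-oxoheptyl)benzoic acid (CNP0177576.0)
Conditions: H2 (1 atm), 10% Pd/C, EtOAc, rt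
Reagents that add atoms: none
Why: Hydrogenolysis of the benzyl ester and the benzyl ether over palladium on carbon, to which the dialkyl ketones, the aryl ester and the methyl ethers are inert, in a neutral medium that leaves the keto acid open-chain.

Compound list
1 | hexanal | CCCCCC=O | starting material
2 | ethyl 2-(bromomethyl)acrylate | C=C(CBr)C(=O)OCC | starting material
3 | [2-(ethoxycarbonyl)prop-2-en-1-yl]indium dibromide (allylindium species drawn in its simplest form; not isolated) | CCOC(=O)C(=C)C[In](Br)Br | intermediate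
4 | ethyl 4-hydroxy-2-methylidenenonanoate (racemic) | CCCCCC(O)CC(=C)C(=O)OCC | intermediate
5 | ethyl 2-methylidene-4-oxononanoate | CCCCCC(=O)CC(=C)C(=O)OCC | intermediate
6 | ethyl 2-[(2-pentyl-1,3-dioxolan-2-yl)methyl]prop-2-enoate | CCCCCC1(CC(=C)C(=O)OCC)OCCO1 | intermediate
7 | 2-[(2-pentyl-1,3-dioxolan-2-yl)methyl]prop-2-enoic acid | CCCCCC1(CC(=C)C(=O)O)OCCO1 | intermediate
8 | mono-benzyl malonate (3-(benzyloxy)-3-oxopropanoic acid) | O=C(O)CC(=O)OCc1ccccc1 | starting material
9 | 1-{2-[(2-pentyl-1,3-dioxolan-2-yl)methyl]prop-2-enoyl}-1H-imidazole (not isolated) | CCCCCC1(CC(=C)C(=O)n2ccnc2)OCCO1 | intermediate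
10 | 2-[(benzyloxy)carbonyl]-3-oxo-4-[(2-pentyl-1,3-dioxolan-2-yl)methyl]pent-4-enoic acid (racemic; present as its magnesium chelate; not isolated) | CCCCCC1(CC(=C)C(=O)C(C(=O)O)C(=O)OCc2ccccc2)OCCO1 | intermediate
11 | benzyl 3-oxo-4-[(2-pentyl-1,3-dioxolan-2-yl)methyl]pent-4-enoate | CCCCCC1(CC(=C)C(=O)CC(=O)OCc2ccccc2)OCCO1 | intermediate
12 | benzyl 2-diazo-3-oxo-4-[(2-pentyl-1,3-dioxolan-2-yl)methyl]pent-4-enoate | C=C(CC1(CCCCC)OCCO1)C(=O)C(=[N+]=[N-])C(=O)OCc1ccccc1 | intermediate
13 | chloroacetaldehyde dimethyl acetal (2-chloro-1,1-dimethoxyethane) | COC(CCl)OC | starting material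
14 | 1-chloro-2-methoxyethene (E/Z mixture; not isolated) | COC=CCl | intermediate
15 | sodium methoxyacetylide (not isolated) | [Na+].[C-]#COC | intermediate
16 | methoxyacetylene (methoxyethyne) | C#COC | intermediate
17 | benzyl 2-(oxomethylidene)-3-[(2-pentyl-1,3-dioxolan-2-yl)methyl]but-3-enoate (vinylketene; not isolated) | O=C=C(C(=O)OCc1ccccc1)C(=C)CC1(CCCCC)OCCO1 | intermediate
18 | benzyl 2-methoxy-4-oxo-1-[3-(2-pentyl-1,3-dioxolan-2-yl)prop-1-en-2-yl]cyclobut-2-ene-1-carboxylate (racemic; not isolated) | COC1=CC(=O)C1(C(=O)OCc1ccccc1)C(=C)CC1(CCCCC)OCCO1 | intermediate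
19 | benzyl (2Z)-3-methoxy-5-oxo-2-[3-(2-pentyl-1,3-dioxolan-2-yl)prop-1-en-2-yl]penta-2,4-dienoate (dienylketene, alkenyl group cis to the ketene arm; not isolated) | O=C=C/C(OC)=C(/C(=O)OCc1ccccc1)C(=C)CC1(CCCCC)OCCO1 | intermediate
20 | benzyl 6-methoxy-4-oxo-2-[(2-pentyl-1,3-dioxolan-2-yl)methyl]cyclohexa-1,5-diene-1-carboxylate (not isolated) | O=C1C=C(OC)C(C(=O)OCc2ccccc2)=C(CC2(CCCCC)OCCO2)C1 | intermediate
21 | benzyl 4-hydroxy-2-methoxy-6-[(2-pentyl-1,3-dioxolan-2-yl)methyl]benzoate | CCCCCC1(Cc2cc(O)cc(OC)c2C(=O)OCc2ccccc2)OCCO1 | intermediate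
22 | methyl orsellinate (methyl 2,4-dihydroxy-6-methylbenzoate) | COC(=O)c1c(C)cc(O)cc1O | starting material
23 | methyl 2-hydroxy-4-methoxy-6-methylbenzoate | COC(=O)c1c(C)cc(OC)cc1O | intermediate
24 | methyl 2-(benzyloxy)-4-methoxy-6-methylbenzoate | COC(=O)c1c(C)cc(OC)cc1OCc1ccccc1 | intermediate
25 | N-methoxy-N-methylhexanamide | CCCCCC(=O)N(C)OC | starting material
26 | methyl 2-(benzyloxy)-6-(lithiomethyl)-4-methoxybenzoate (not isolated) | [Li]Cc1cc(OC)cc(OCc2ccccc2)c1C(=O)OC | intermediate
27 | lithium alkoxide of methyl 2-(benzyloxy)-6-{2-hydroxy-2-[methoxy(methyl)amino]heptyl}-4-methoxybenzoate (racemic; not isolated) | CCCCCC(O[Li])(Cc1cc(OC)cc(OCc2ccccc2)c1C(=O)OC)N(C)OC | intermediate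
28 | methyl 2-(benzyloxy)-4-methoxy-6-(2-oxoheptyl)benzoate | CCCCCC(=O)Cc1cc(OC)cc(OCc2ccccc2)c1C(=O)OC | intermediate
29 | methyl 2-(benzyloxy)-4-methoxy-6-[(2-pentyl-1,3-dioxolan-2-yl)methyl]benzoate | CCCCCC1(Cc2cc(OC)cc(OCc3ccccc3)c2C(=O)OC)OCCO1 | intermediate
30 | 2-(benzyloxy)-4-methoxy-6-[(2-pentyl-1,3-dioxolan-2-yl)methyl]benzoic acid | CCCCCC1(Cc2cc(OC)cc(OCc3ccccc3)c2C(=O)O)OCCO1 | intermediate
31 | O-acylisourea of 30 with N,N'-dicyclohexylcarbodiimide (not isolated) | CCCCCC1(Cc2cc(OC)cc(OCc3ccccc3)c2C(=O)OC(=NC2CCCCC2)NC2CCCCC2)OCCO1 | intermediate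
32 | benzyl 4-({2-(benzyloxy)-4-methoxy-6-[(2-pentyl-1,3-dioxolan-2-yl)methyl]benzoyl}oxy)-2-methoxy-6-[(2-pentyl-1,3-dioxolan-2-yl)methyl]benzoate | CCCCCC1(Cc2cc(OC)cc(OCc3ccccc3)c2C(=O)Oc2cc(CC3(CCCCC)OCCO3)c(C(=O)OCc3ccccc3)c(OC)c2)OCCO1 | intermediate
33 | benzyl 4-{[2-(benzyloxy)-4-methoxy-6-(2-oxoheptyl)benzoyl]oxy}-2-methoxy-6-(2-oxoheptyl)benzoate | CCCCCC(=O)Cc1cc(OC)cc(OCc2ccccc2)c1C(=O)Oc1cc(CC(=O)CCCCC)c(C(=O)OCc2ccccc2)c(OC)c1 | intermediate
34 | 4-{[2-hydroxy-4-methoxy-6-(2-oxoheptyl)benzoyl]oxy}-2-methoxy-6-(2-oxoheptyl)benzoic acid (CNP0177576.0) | CCCCCC(=O)Cc1cc(OC)cc(O)c1C(=O)Oc1cc(CC(=O)CCCCC)c(C(=O)O)c(OC)c1 | target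

Total step count: 16 (fallbacks not counted).
Longest linear sequence: 10 steps (steps 1–6, 8, 14, 15, 16).

Steps most likely to fail

Step 8. The ester-substituted ketene may be consumed by hetero-[4+2] addition of the ynol ether across its ester carbonyl, by dimerization, or by acylating the phenol as it forms, so that the benzannulation pathway is starved. The fallback uses established arene chemistry and sets out from 22 (with 25 as the acyl source). Selective benzylation of the non-chelated 4-hydroxyl (BnBr, K2CO3, acetone) would give methyl 4-(benzyloxy)-2-hydroxy-6-methylbenzoate F1. Methylation of the chelated 2-hydroxyl (MeI, K2CO3, DMF) would give methyl 4-(benzyloxy)-2-methoxy-6-methylbenzoate F2. Lateral lithiation with LiN(i-Pr)2 and acylation with 25 would give methyl 4-(benzyloxy)-2-methoxy-6-(2-oxoheptyl)benzoate F3, and Noyori ketalization would give methyl 4-(benzyloxy)-2-methoxy-6-[(2-pentyl-1,3-dioxolan-2-yl)methyl]benzoate F4. Saponification with KOH in aqueous DMSO would give 4-(benzyloxy)-2-methoxy-6-[(2-pentyl-1,3-dioxolan-2-yl)methyl]benzoic acid F5. Hydrogenolysis (H2, Pd/C, EtOAc) would give 4-hydroxy-2-methoxy-6-[(2-pentyl-1,3-dioxolan-2-yl)methyl]benzoic acid F6. Chemoselective benzylation of the carboxylate in the presence of the phenol (BnBr, KHCO3, DMF, rt) returns to the route at 21.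

Step 14. Acyl transfer from the di-ortho-substituted acyl donor may be so slow that the O-acylisourea rearranges to the unreactive N-acylurea before the phenol is acylated. The fallback separates activation from coupling and sets out from 30. The neutral chlorinating agent 1-chloro-N,N,2-trimethylprop-1-en-1-amine (CH2Cl2, 0 °C) would give 2-(benzyloxy)-4-methoxy-6-[(2-pentyl-1,3-dioxolan-2-yl)methyl]benzoyl chloride F7. This is added to the preformed sodium phenoxide of 21 (NaH, THF, 0 °C), a much stronger nucleophile than the neutral phenol, and the sequence comes back to the route at 32.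

Step 5. Conjugate addition of imidazole or of the malonate enolate to the acryloyl unit, and Michael self-condensation of the alkenyl β-keto ester, may erode the homologation. The fallback avoids both the acyl imidazolide and the free β-keto ester and sets out from 6. Reduction with i-Bu2AlH (CH2Cl2, −78 °C) would give 2-[(2-pentyl-1,3-dioxolan-2-yl)methyl]prop-2-en-1-ol F8, and allylic oxidation with MnO2 (CH2Cl2, rt) would give 2-[(2-pentyl-1,3-dioxolan-2-yl)methyl]prop-2-enal F9. Aldol-type addition of benzyl diazoacetate catalysed by DBU (MeCN, rt) would give racemic benzyl 2-diazo-3-hydroxy-4-[(2-pentyl-1,3-dioxolan-2-yl)methyl]pent-4-enoate F10. Oxidation of the carbinol with IBX (DMSO, rt) comes back to the route at 12, so that steps 4 to 6 are bypassed.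

Further compounds
F1 | step 8 | methyl 4-(benzyloxy)-2-hydroxy-6-methylbenzoate | COC(=O)c1c(C)cc(OCc2ccccc2)cc1O
F2 | step 8 | methyl 4-(benzyloxy)-2-methoxy-6-methylbenzoate | COC(=O)c1c(C)cc(OCc2ccccc2)cc1OC
F3 | step 8 | methyl 4-(benzyloxy)-2-methoxy-6-(2-oxoheptyl)benzoate | CCCCCC(=O)Cc1cc(OCc2ccccc2)cc(OC)c1C(=O)OC
F4 | step 8 | methyl 4-(benzyloxy)-2-methoxy-6-[(2-pentyl-1,3-dioxolan-2-yl)methyl]benzoate | CCCCCC1(Cc2cc(OCc3ccccc3)cc(OC)c2C(=O)OC)OCCO1
F5 | step 8 | 4-(benzyloxy)-2-methoxy-6-[(2-pentyl-1,3-dioxolan-2-yl)methyl]benzoic acid | CCCCCC1(Cc2cc(OCc3ccccc3)cc(OC)c2C(=O)O)OCCO1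
F6 | step 8 | 4-hydroxy-2-methoxy-6-[(2-pentyl-1,3-dioxolan-2-yl)methyl]benzoic acid | CCCCCC1(Cc2cc(O)cc(OC)c2C(=O)O)OCCO1
F7 | step 14 | 2-(benzyloxy)-4-methoxy-6-[(2-pentyl-1,3-dioxolan-2-yl)methyl]benzoyl chloride | CCCCCC1(Cc2cc(OC)cc(OCc3ccccc3)c2C(=O)Cl)OCCO1
F8 | step 5 | 2-[(2-pentyl-1,3-dioxolan-2-yl)methyl]prop-2-en-1-ol | C=C(CO)CC1(CCCCC)OCCO1
F9 | step 5 | 2-[(2-pentyl-1,3-dioxolan-2-yl)methyl]prop-2-enal | C=C(C=O)CC1(CCCCC)OCCO1
F10 | step 5 | benzyl 2-diazo-3-hydroxy-4-[(2-pentyl-1,3-dioxolan-2-yl)methyl]pent-4-enoate (racemic) | C=C(CC1(CCCCC)OCCO1)C(O)C(=[N+]=[N-])C(=O)OCc1ccccc1
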